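The tridepside is cut at the ester between ring B and ring C. This gives a perbenzylated ring A–ring B acid and a ring C phenol. Ring C carries two meta oxygens that must be distinguished, OMe on C2 and O-acyl on C4, so ring C is built around them rather than differentiated afterwards. A benzyl 4-methoxy-6-methyl-2-pyranone-5-carboxylate brings C1, C2, C3 and C6 with ester, methoxy and methyl in place. 1,1-Bis(trimethylsilyloxy)ethene brings C4 and C5. One thermal operation forms C3–C4 and C5–C6, expels CO2 and silanol, and leaves the C4 hydroxyl as the only free oxygen. Acylation and global hydrogenolysis finish the route.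

Key step: step 4

Remark: the target is achiral, so no stereodescriptor is needed. Ring C is numbered C1 (carboxyl-bearing carbon), C2 (OMe), C4 (acyloxy), C6 (methyl). Pyranone positions are always named as "pyranone C3" and so on.

Step 1
Reactants: 1 benzyl acetoacetate; 2 malonyl dichloride
Product: 3 benzyl 4-hydroxy-6-methyl-2-oxo-2H-pyran-5-carboxylate
Conditions: 1:1, CH2Cl2 (concentrated), 0 °C to rt, N2 sweep
Reagents that add atoms: none
Why: Double acylation of the β-keto ester enol by the bis-acid chloride (C-acylation at the α-carbon, O-acylation at the enol oxygen) is the established malonyl dichloride annulation of 1,3-dicarbonyl compounds to 4-hydroxy-2-pyranones, and equimolar amounts keep 3 from being annulated a second time.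

Step 2
Reactants: 3 benzyl 4-hydroxy-6-methyl-2-oxo-2H-pyran-5-carboxylate
Product: 4 benzyl 4-methoxy-6-methyl-2-oxo-2H-pyran-5-carboxylate
Conditions: Me2SO4, K2CO3, acetone, reflux
Reagents that add atoms: dimethyl sulfate COS(=O)(=O)OC
Why: Williamson-type O-alkylation of the vinylogous acid, since 4-hydroxy-2-pyranones are methylated at the C4 oxygen by the hard electrophile Me2SO4 under carbonate conditions, which fixes the ring C methoxy group before the arene exists.

Step 3
Reactants: 5 trimethylsilyl acetate
Product: 7 1,1-bis(trimethylsilyloxy)ethene, via lithium enolate 6 (not isolated)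
Conditions: LiN(iPr)2, THF, −78 °C; Me3SiCl, −78 °C to rt; distillation under reduced pressure
Reagents that add atoms: chlorotrimethylsilane C[Si](C)(C)Cl
Why: Kinetic ester enolization followed by O-silylation (silyl ketene acetal formation), in which the hard silyl chloride traps the enolate oxygen at low temperature and the volatile product is freed from C-silylated material by distillation.

Step 4
Reactants: 4 benzyl 4-methoxy-6-methyl-2-oxo-2H-pyran-5-carboxylate; 7 1,1-bis(trimethylsilyloxy)ethene
Product: 11 benzyl 4-hydroxy-2-methoxy-6-methylbenzoate, via bridged lactone 8 (not isolated), via dihydrobenzene 9 (not isolated), via aryl silyl ether 10 (not isolated)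
Conditions: 7 (4 equiv), toluene, sealed tube, 120 °C; then 1 M HCl, THF, rt
Reagents that add atoms: none
Why: Inverse-electron-demand Diels–Alder reaction: the acceptor-substituted diene C3=C4–C5=C6 of 4 takes up the electron-rich alkene 7 in an asynchronous [4+2] addition in which the nucleophilic CH2 bonds to pyranone C6 and the acetal carbon to pyranone C3, giving bridged lactone 8. Cycloreversion of 8 expels CO2 to give diene 9, 1,2-elimination of Me3SiOH across ring C C4–C5 aromatizes 9 to 10, and the acidic work-up cleaves the aryl silyl ether. The closest known reaction type is the cycloaddition of 2-pyranone-5-carboxylates (coumalates) with ketene acetals and enol ethers, which gives para-oxygenated benzoates after CO2 extrusion. Ring C is closed in an intermolecular [4+2] mode, four carbons coming from 4 and two from 7, so that both new bonds (C3–C4 and C5–C6) arise in the same event and no separate cyclization is required. The two bridgehead stereocenters of racemic 8 vanish on aromatization, so no stereocontrol is needed. The only selectivity required is regiochemical, and it is secured twice over: pyranone C6 is the β-carbon of the C5 ester and the δ-carbon of the lactone carbonyl, while the C4 methoxy group polarizes pyranone C3 towards the electrophilic acetal carbon, which places the new oxygen para to the ester and keeps the methoxy oxygen, installed beforehand, out of any competition.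

Step 5
Reactants: 12 2,4-dihydroxy-6-methylbenzaldehyde
Product: 13 2,4-bis(benzyloxy)-6-methylbenzaldehyde
Conditions: BnBr (2.4 equiv), K2CO3, DMF, 60 °C
Reagents that add atoms: benzyl bromide BrCc1ccccc1
Why: Williamson ether synthesis, in which warming in DMF also alkylates the hydroxyl that is hydrogen-bonded to the formyl group.

Step 6
Reactants: 13 2,4-bis(benzyloxy)-6-methylbenzaldehyde
Product: 14 2,4-bis(benzyloxy)-6-methylbenzoic acid
Conditions: NaClO2, NaH2PO4, 2-methyl-2-butene (excess), tBuOH/THF/H2O, rt
Reagents that add atoms: sodium chlorite [Na+].[O-]Cl=O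
Why: Pinnick oxidation converts the hindered, electron-rich aldehyde into the acid under buffered conditions, and excess 2-methyl-2-butene intercepts HOCl before it can chlorinate the ring.

Step 7
Reactants: 14 2,4-bis(benzyloxy)-6-methylbenzoic acid; 12 2,4-dihydroxy-6-methylbenzaldehyde
Product: 16 4-formyl-3-hydroxy-5-methylphenyl 2,4-bis(benzyloxy)-6-methylbenzoate, via O-acylisourea 15 (not isolated)
Conditions: DCC, DMAP (cat.), CH2Cl2, 0 °C to rt
Reagents that add atoms: none
Why: Steglich esterification, in which the C4 hydroxyl of 12 is the free and more acidic one whereas the C2 hydroxyl is tied up in a hydrogen bond to the adjacent formyl group, so monoacylation at O4 is expected and the formyl group serves as the latent ring B carboxyl.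

Step 8
Reactants: 16 4-formyl-3-hydroxy-5-methylphenyl 2,4-bis(benzyloxy)-6-methylbenzoate
Product: 17 3-(benzyloxy)-4-formyl-5-methylphenyl 2,4-bis(benzyloxy)-6-methylbenzoate
Conditions: BnBr (1.5 equiv), K2CO3 (anhydrous), DMF, 40 °C
Reagents that add atoms: benzyl bromide BrCc1ccccc1
Why: Williamson ether synthesis on the remaining chelated phenol, while the di-ortho-substituted, electron-rich aryl ester is shielded against attack under anhydrous carbonate conditions.

Step 9
Reactants: 17 3-(benzyloxy)-4-formyl-5-methylphenyl 2,4-bis(benzyloxy)-6-methylbenzoate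
Product: 18 2-(benzyloxy)-4-{[2,4-bis(benzyloxy)-6-methylbenzoyl]oxy}-6-methylbenzoic acid
Conditions: NaClO2, NaH2PO4, 2-methyl-2-butene (excess), tBuOH/THF/H2O, rt
Reagents that add atoms: sodium chlorite [Na+].[O-]Cl=O
Why: Pinnick oxidation, whose weakly acidic buffer leaves the aryl ester and the benzyl ethers untouched.

Step 10
Reactants: 18 2-(benzyloxy)-4-{[2,4-bis(benzyloxy)-6-methylbenzoyl]oxy}-6-methylbenzoic acid; 11 benzyl 4-hydroxy-2-methoxy-6-methylbenzoate
Product: 20 benzyl 4-{[2-(benzyloxy)-4-{[2,4-bis(benzyloxy)-6-methylbenzoyl]oxy}-6-methylbenzoyl]oxy}-2-methoxy-6-methylbenzoate, via mixed anhydride 19 (not isolated)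
Conditions: (CF3CO)2O, toluene, rt
Reagents that add atoms: none
Why: Mixed-anhydride esterification (the classical trifluoroacetic anhydride depside coupling), in which the electron-rich, di-ortho-substituted acyl trifluoroacetate reacts through an acylium-like species that escapes the steric block on addition–elimination, and 11 offers a single unhindered hydroxyl.

Step 11
Reactants: 20 benzyl 4-{[2-(benzyloxy)-4-{[2,4-bis(benzyloxy)-6-methylbenzoyl]oxy}-6-methylbenzoyl]oxy}-2-methoxy-6-methylbenzoate
Product: 21 4-{[4-(2,4-dihydroxy-6-methylbenzoyloxy)-2-hydroxy-6-methylbenzoyl]oxy}-2-methoxy-6-methylbenzoic acid (target)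
Conditions: H2 (1 atm), Pd/C (10 wt % Pd on carbon), EtOAc, rt
Reagents that add atoms: none
Why: Catalytic hydrogenolysis cleaves the three benzyl ethers and the benzyl ester in one operation, and a non-nucleophilic solvent at room temperature avoids alcoholysis of the depside links and decarboxylation of the product acid.

Compound list
1 | benzyl acetoacetate | CC(=O)CC(=O)OCc1ccccc1 | starting material
2 | malonyl dichloride | O=C(Cl)CC(=O)Cl | starting material
3 | benzyl 4-hydroxy-6-methyl-2-oxo-2H-pyran-5-carboxylate | CC1=C(C(=O)OCc2ccccc2)C(O)=CC(=O)O1 | intermediate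
4 | benzyl 4-methoxy-6-methyl-2-oxo-2H-pyran-5-carboxylate | COC1=CC(=O)OC(C)=C1C(=O)OCc1ccccc1 | intermediate
5 | trimethylsilyl acetate | CC(=O)O[Si](C)(C)C | starting material
6 | lithium enolate of trimethylsilyl acetate | [Li+].C=C([O-])O[Si](C)(C)C | intermediate
7 | 1,1-bis(trimethylsilyloxy)ethene | C=C(O[Si](C)(C)C)O[Si](C)(C)C | intermediate
8 | bridged lactone: benzyl 5-methoxy-1-methyl-3-oxo-8,8-bis(trimethylsilyloxy)-2-oxabicyclo[2.2.2]oct-5-ene-6-carboxylate (racemic) | CC12CC(O[Si](C)(C)C)(O[Si](C)(C)C)C(C(=O)O1)C(OC)=C2C(=O)OCc1ccccc1 | intermediate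
9 | dihydrobenzene: benzyl 6-methoxy-2-methyl-4,4-bis(trimethylsilyloxy)cyclohexa-1,5-diene-1-carboxylate | COC1=CC(O[Si](C)(C)C)(O[Si](C)(C)C)CC(C)=C1C(=O)OCc1ccccc1 | intermediate
10 | aryl silyl ether: benzyl 2-methoxy-6-methyl-4-(trimethylsilyloxy)benzoate | COc1cc(O[Si](C)(C)C)cc(C)c1C(=O)OCc1ccccc1 | intermediate
11 | benzyl 4-hydroxy-2-methoxy-6-methylbenzoate | COc1cc(O)cc(C)c1C(=O)OCc1ccccc1 | intermediate
12 | 2,4-dihydroxy-6-methylbenzaldehyde | Cc1cc(O)cc(O)c1C=O | starting material
13 | 2,4-bis(benzyloxy)-6-methylbenzaldehyde | Cc1cc(OCc2ccccc2)cc(OCc2ccccc2)c1C=O | intermediate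
14 | 2,4-bis(benzyloxy)-6-methylbenzoic acid | Cc1cc(OCc2ccccc2)cc(OCc2ccccc2)c1C(=O)O | intermediate
15 | O-acylisourea from 14 and DCC | Cc1cc(OCc2ccccc2)cc(OCc2ccccc2)c1C(=O)OC(=NC1CCCCC1)NC1CCCCC1 | intermediate
16 | 4-formyl-3-hydroxy-5-methylphenyl 2,4-bis(benzyloxy)-6-methylbenzoate | Cc1cc(OCc2ccccc2)cc(OCc2ccccc2)c1C(=O)Oc1cc(C)c(C=O)c(O)c1 | intermediate
17 | 3-(benzyloxy)-4-formyl-5-methylphenyl 2,4-bis(benzyloxy)-6-methylbenzoate | Cc1cc(OCc2ccccc2)cc(OCc2ccccc2)c1C(=O)Oc1cc(C)c(C=O)c(OCc2ccccc2)c1 | intermediate
18 | 2-(benzyloxy)-4-{[2,4-bis(benzyloxy)-6-methylbenzoyl]oxy}-6-methylbenzoic acid | Cc1cc(OCc2ccccc2)cc(OCc2ccccc2)c1C(=O)Oc1cc(C)c(C(=O)O)c(OCc2ccccc2)c1 | intermediate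
19 | mixed anhydride of 18 and trifluoroacetic acid | Cc1cc(OCc2ccccc2)cc(OCc2ccccc2)c1C(=O)Oc1cc(C)c(C(=O)OC(=O)C(F)(F)F)c(OCc2ccccc2)c1 | intermediate
20 | benzyl 4-{[2-(benzyloxy)-4-{[2,4-bis(benzyloxy)-6-methylbenzoyl]oxy}-6-methylbenzoyl]oxy}-2-methoxy-6-methylbenzoate | COc1cc(OC(=O)c2c(C)cc(OC(=O)c3c(C)cc(OCc4ccccc4)cc3OCc3ccccc3)cc2OCc2ccccc2)cc(C)c1C(=O)OCc1ccccc1 | intermediate
21 | 4-{[4-(2,4-dihydroxy-6-methylbenzoyloxy)-2-hydroxy-6-methylbenzoyl]oxy}-2-methoxy-6-methylbenzoic acid | COc1cc(OC(=O)c2c(C)cc(OC(=O)c3c(C)cc(O)cc3O)cc2O)cc(C)c1C(=O)O | target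

Total step count: 11.

Longest linear sequence: 7 steps (5, 6, 7, 8, 9, 10, 11). The ring C branch (1, 2, 4, 10, 11) has 5 steps.

Steps most likely to fail

Step 4. The cycloaddition may be too slow. The C4 methoxy donor lowers the electron demand of the diene, and the C6 methyl group crowds the terminus that must accept the CH2 carbon. O-to-C silyl migration of the ketene acetal, or its protonation by released silanol, could then outrun the addition. The fallback gives up ring construction and differentiates the two oxygens of a preformed resorcinol through chelation. It sets out from 12 and comes back at 11.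
- Monobenzylation of 12 at the non-chelated C4 hydroxyl (BnBr 1 equiv, NaHCO3, MeCN, 60 °C) should give 4-(benzyloxy)-2-hydroxy-6-methylbenzaldehyde F1.
- Methylation of the chelated hydroxyl (MeI, K2CO3, DMF) should give 4-(benzyloxy)-2-methoxy-6-methylbenzaldehyde F2.
- Pinnick oxidation should give 4-(benzyloxy)-2-methoxy-6-methylbenzoic acid F3.
- Hydrogenolysis (H2, Pd/C, EtOAc) should give 4-hydroxy-2-methoxy-6-methylbenzoic acid F4.
- Carboxylate-selective alkylation (BnBr, KHCO3, DMF, rt) should deliver 11.

Step 1. The first-formed hydroxypyranone may be annulated again by malonyl dichloride, the acid chloride may self-condense, and the HCl released may erode the benzyl ester. The fallback separates the two acylations. It sets out from 1 and comes back at 3.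
- C-acylation of the magnesium chelate of 1 (MgCl2, pyridine, CH2Cl2, 0 °C) with methyl 3-chloro-3-oxopropanoate should give 1-benzyl 5-methyl 2-acetyl-3-oxopentanedioate F5.
- Base-induced enol lactonization of this 3,5-dioxo ester (DBU, toluene, reflux), with loss of methanol, should close the ring to 3.

Step 10. Capture of the hindered acyl donor may be sluggish. This would leave time for acyl exchange at the existing ring A–ring B aryl ester and for acid-induced loss of the ortho benzyl ether. The fallback reverses the order of assembly, so that only monomeric acids, usable in excess, are ever activated. It sets out from 12, takes in 11 and 14, and comes back at 20.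
- Selective protection of the C4 hydroxyl of 12 (MOMCl, iPr2NEt, CH2Cl2, 0 °C) should give 2-hydroxy-4-(methoxymethoxy)-6-methylbenzaldehyde F6.
- Benzylation (BnBr, K2CO3, DMF) should give 2-(benzyloxy)-4-(methoxymethoxy)-6-methylbenzaldehyde F7.
- Pinnick oxidation should give 2-(benzyloxy)-4-(methoxymethoxy)-6-methylbenzoic acid F8.
- Steglich esterification of F8 with 11 (DCC, DMAP, CH2Cl2) should give benzyl 4-{[2-(benzyloxy)-4-(methoxymethoxy)-6-methylbenzoyl]oxy}-2-methoxy-6-methylbenzoate F9.
- Acetal cleavage (HCl, iPrOH/THF, 40 °C) should give benzyl 4-{[2-(benzyloxy)-4-hydroxy-6-methylbenzoyl]oxy}-2-methoxy-6-methylbenzoate F10.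
- A second Steglich esterification with 14 should give 20.

Further compounds
F1 | step 4 | 4-(benzyloxy)-2-hydroxy-6-methylbenzaldehyde | Cc1cc(OCc2ccccc2)cc(O)c1C=O
F2 | step 4 | 4-(benzyloxy)-2-methoxy-6-methylbenzaldehyde | COc1cc(OCc2ccccc2)cc(C)c1C=O
F3 | step 4 | 4-(benzyloxy)-2-methoxy-6-methylbenzoic acid | COc1cc(OCc2ccccc2)cc(C)c1C(=O)O
F4 | step 4 | 4-hydroxy-2-methoxy-6-methylbenzoic acid | COc1cc(O)cc(C)c1C(=O)O
F5 | step 1 | 1-benzyl 5-methyl 2-acetyl-3-oxopentanedioate | COC(=O)CC(=O)C(C(C)=O)C(=O)OCc1ccccc1
F6 | step 10 | 2-hydroxy-4-(methoxymethoxy)-6-methylbenzaldehyde | COCOc1cc(C)c(C=O)c(O)c1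
F7 | step 10 | 2-(benzyloxy)-4-(methoxymethoxy)-6-methylbenzaldehyde | COCOc1cc(C)c(C=O)c(OCc2ccccc2)c1
F8 | step 10 | 2-(benzyloxy)-4-(methoxymethoxy)-6-methylbenzoic acid | COCOc1cc(C)c(C(=O)O)c(OCc2ccccc2)c1
F9 | step 10 | benzyl 4-{[2-(benzyloxy)-4-(methoxymethoxy)-6-methylbenzoyl]oxy}-2-methoxy-6-methylbenzoate | COCOc1cc(C)c(C(=O)Oc2cc(C)c(C(=O)OCc3ccccc3)c(OC)c2)c(OCc2ccccc2)c1
F10 | step 10 | benzyl 4-{[2-(benzyloxy)-4-hydroxy-6-methylbenzoyl]oxy}-2-methoxy-6-methylbenzoate | Oc1cc(C)c(C(=O)Oc2cc(C)c(C(=O)OCc3ccccc3)c(OC)c2)c(OCc2ccccc2)c1
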